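**Plan**

1. Retrosynthesis: the aryl ester is removed from O–C4. The C6 carbinol goes back to a C6 ketone (through an exocyclic epoxide) and the C4 carbinol to a C4 ketone. The resulting cyclohept-7-ene-4,6-dione is cut at C3a–C4 and C5–C6, which removes C4–C5 as a ketene unit and leaves a cis-bicyclo[3.3.0]octenone.
2. Enabling feature: the 1,3-dioxygenated array C4–C5(H2)–C6 on the seven-membered ring is the retron of a ketene/silyl enol ether [2+2] cycloaddition followed by retro-aldol opening. Quaternary C8a leaves C3a as the only enolisable position of the five-membered enone (C3a, C6, C7, C8, C8a), so a single 2-siloxydiene can form.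
3. Forward order: ring B as a cyclopentenone (asymmetric conjugate addition, dehydrogenation); ring A by intramolecular aldol onto an isopropyl ketone; two-carbon expansion of ring B to the cycloheptenedione; then C4, C6 and the ester.
4. Stereochemistry: C8a from the chiral copper catalyst; C3 from the chelated aldol in the cis-diquinane; C3a by equilibration to the cis-fused hydroazulene; C4 by hydride delivery from the C3 hydroxyl; C6 by epoxidation directed by the C4 hydroxyl.

Key step: step 7

Remark: locants C1–C8a are those of the hydroazulene skeleton of the target and are used for the corresponding atoms of all intermediates. The target is the cis-fused isomer: H-3a, CH3-8a, O–C4 and O–C6 lie on one face, and HO–C3 lies on the other.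

**Route**

Step 1
Reactants: 1 3-methylcyclopent-2-en-1-one; 2 5-bromo-2-methylpent-2-ene
Product: 4 (3S)-3-methyl-3-(4-methylpent-3-en-1-yl)cyclopentan-1-one, via Grignard reagent 3 (not isolated)
Conditions: 2, Mg, Et2O, reflux; then 1, Cu(OTf)2 (3 mol%), chiral C2-symmetric imidazolinium salt (carbene ligand precursor, 4 mol%), Et2O, −30 °C; aq. NH4Cl
Reagents that add atoms: none
Why: Copper-catalysed asymmetric conjugate addition of a Grignard reagent to a β-methyl cyclic enone is an established way to β-quaternary cyclopentanones, and the enantiomer of the carbene ligand is chosen so that the enone face is attacked that makes C8a S.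

Step 2
Reactants: 4
Product: 6 (4R)-4-methyl-4-(4-methylpent-3-en-1-yl)cyclopent-2-en-1-one, via silyl enol ether 5 (not isolated)
Conditions: LiN(iPr)2, Me3SiCl, THF, −78 °C; then Pd(OAc)2 (1.1 equiv), MeCN, rt
Reagents that add atoms: chlorotrimethylsilane, C[Si](C)(C)Cl (its silyl group is carried only by 5 and is lost again in this step)
Why: Saegusa–Ito oxidation: kinetic deprotonation takes the unhindered CH2 (C7) remote from the quaternary carbon, and because C8a bears no hydrogen the only enone that can form is the C7=C8 one.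

Step 3
Reactants: 6
Product: 7 (4R)-4-[2-(3,3-dimethyloxiran-2-yl)ethyl]-4-methylcyclopent-2-en-1-one (both oxirane epimers)
Conditions: mCPBA, NaHCO3, CH2Cl2, 0 °C
Reagents that add atoms: mCPBA, OOC(=O)c1cccc(Cl)c1
Why: Prilezhaev epoxidation takes the electron-rich trisubstituted alkene and leaves the electron-poor enone alkene; the new oxirane stereocentre is removed in step 4 and needs no control.

Step 4
Reactants: 7
Product: 8 (4R)-4-methyl-4-(4-methyl-3-oxopentyl)cyclopent-2-en-1-one
Conditions: BF3·OEt2 (0.3 equiv), CH2Cl2, −78 → −20 °C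
Reagents that add atoms: none
Why: Meinwald rearrangement: the Lewis acid opens the oxirane at its tertiary carbon and a 1,2-hydride shift gives the isopropyl ketone (the future C3 carbonyl).

Step 5
Reactants: 8
Product: 9 (3aS,6R,6aR)-6-hydroxy-3a-methyl-6-(propan-2-yl)-4,5,6,6a-tetrahydropentalen-1(3aH)-one (cis-fused)
Conditions: LiN(SiMe3)2 (1.1 equiv), THF, −78 → −20 °C; AcOH quench at −78 °C
Reagents that add atoms: none
Why: Intramolecular aldol addition (5-exo closure of ring A) of the α'-enolate at C3a, the only enolisable ring carbon, can only give the cis-fused bicyclo[3.3.0]octane, and the lithium chelate between enolate oxygen and ketone oxygen puts the new C3–O bond on the concave face and the isopropyl group on the convex face, which sets C3 (R) relative to C8a.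

Step 6
Reactants: 9
Product: 10 (1R,3aS)-3a-methyl-1-(propan-2-yl)-1,6-bis[(trimethylsilyl)oxy]-1,2,3,3a-tetrahydropentalene
Conditions: Me3SiOTf (3 equiv), Et3N (5 equiv), CH2Cl2, 0 °C → rt; used crude
Reagents that add atoms: trimethylsilyl triflate, C[Si](C)(C)OS(=O)(=O)C(F)(F)F
Why: Silyl triflate/amine soft enolisation silylates the tertiary alcohol and converts the enone into its cross-conjugated silyl dienol ether; C3a–H is the only α'-hydrogen and C8a has no γ-hydrogen, so only this 2-siloxydiene can form.

Step 7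
Reactants: 10; 11 dichloroacetyl chloride
Product: 13 (1S,4R,7S,10R)-3,3-dichloro-7-methyl-10-(propan-2-yl)-4,10-bis[(trimethylsilyl)oxy]tricyclo[5.3.0.0^1,4]dec-5-en-2-one (cyclobutanone cis-fused to ring B), via dichloroketene 12 (not isolated)
Conditions: 11 (1.5 equiv, slow addition), Et3N, hexane, rt
Reagents that add atoms: none
Why: Dichloroketene, released from the acid chloride 11 by Et3N, adds across the silyl enol ether double bond of 10 (C3a=C6) in a concerted but asynchronous [2+2] cycloaddition: its carbonyl carbon (future C4) bonds to the nucleophilic terminus C3a and the CCl2 carbon (future C5) closes onto C6, whose developing positive charge is stabilised by the silyloxy group and the adjacent C7=C8 double bond. The closest known reaction type is the cycloaddition of dichloroketene to cycloalkanone silyl enol ethers that is used for two-carbon ring expansion to cycloalkane-1,3-diones. The four-membered ring is closed by this intermolecular cycloaddition and is necessarily cis-fused to ring B; no other ring is closed. The two new stereocentres (C3a and C6 of the adduct) arise from addition to the face that keeps rings A and B cis-fused (new C3a–C4 bond syn to the angular methyl), and both are erased in step 8, so their sense does not matter. The step needs regio- and site-selectivity: the polarisation of the 2-siloxydiene allows bond formation to start only at C3a, the electrophilic ketene prefers the enol ether to the C7=C8 alkene, and quaternary C8a guarantees that 10 is the only dienol ether of 9.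

Step 8
Reactants: 13
Product: 15 (3R,3aR,8aS)-3-hydroxy-8a-methyl-3-(propan-2-yl)-2,3,3a,8a-tetrahydroazulene-4,6(1H,5H)-dione (cis-fused), via dechlorinated cyclobutanone 14 (not isolated)
Conditions: Zn, AcOH, iPrOH/H2O, 0 °C → rt; then Bu4NF, AcOH, THF, 0 °C; then DBU (0.3 equiv), MeCN, rt
Reagents that add atoms: none
Why: Zinc/acetic acid removes both chlorines first (so that the later fragmentation cannot be diverted toward a dichloro enolate), fluoride desilylation then triggers retro-aldol cleavage of the strained fusion bond C3a–C6 as in the known conversion of such adducts into cycloalkane-1,3-diones, and base equilibration of the epimerisable C3a should favour the cis-fused epimer, in which C4 avoids the isopropyl and angular methyl groups.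

Step 9
Reactants: 15
Product: 16 (3R,3aS,4S,8aS)-3,4-dihydroxy-8a-methyl-3-(propan-2-yl)-2,3,3a,4,5,8a-hexahydroazulen-6(1H)-one
Conditions: Me4NBH(OAc)3 (1.5 equiv), MeCN/AcOH (1:1), −30 °C; aq. sodium potassium tartrate
Reagents that add atoms: none
Why: Evans–Saksena reduction: the alkoxy(acetoxy)borohydride formed at the C3 hydroxyl delivers hydride intramolecularly to the face of the C4 carbonyl on which C3–O lies, giving the 1,3-anti diol (4S), while the conjugated C6 carbonyl, which has no β-hydroxyl in 15, should be left.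

Step 10
Reactants: 16
Product: 17 (3R,3aS,4S,8aS)-8a-methyl-6-methylidene-3-(propan-2-yl)-1,2,3,3a,4,5,6,8a-octahydroazulene-3,4-diol
Conditions: Zn, CH2Br2, TiCl4, THF/CH2Cl2, 0 °C → rt
Reagents that add atoms: dibromomethane, BrCBr
Why: Takai–Lombardo methylenation is non-basic, so the β-hydroxy enone is converted into the exocyclic alkene without retro-aldol cleavage or β-elimination, and free hydroxyl groups are tolerated.

Step 11
Reactants: 17
Product: 18 (3R,3aS,4S,6R,8aS)-8a-methyl-3-(propan-2-yl)-2,3,3a,4,5,8a-hexahydro-1H-spiro[azulene-6,2'-oxirane]-3,4-diol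
Conditions: VO(acac)2 (5 mol%), tBuOOH, CH2Cl2, 0 °C → rt
Reagents that add atoms: tert-butyl hydroperoxide, CC(C)(C)OO
Why: Vanadium-catalysed hydroxyl-directed epoxidation: the homoallylic C4 hydroxyl binds the vanadium peroxide and delivers oxygen to its own face of the exocyclic alkene, which sets the C6–O bond cis to O–C4 (6R); the C7=C8 alkene is remote from the directing group and shielded by quaternary C8a.

Step 12
Reactants: 18
Product: 19 (3R,3aS,4S,6R,8aS)-6,8a-dimethyl-3-(propan-2-yl)-1,2,3,3a,4,5,6,8a-octahydroazulene-3,4,6-triol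
Conditions: LiBHEt3 (4 equiv), THF, 0 °C; aq. NH4Cl
Reagents that add atoms: none
Why: Hydride opens the 1,1-disubstituted oxirane by SN2 attack at its unhindered CH2 terminus, which creates the C6 methyl group and leaves the C6–O bond, and hence the configuration set in step 11, untouched.

Step 13
Reactants: 19; 20 4-acetoxybenzoyl chloride
Product: 21 (3R,3aS,4S,6R,8aS)-3,6-dihydroxy-6,8a-dimethyl-3-(propan-2-yl)-1,2,3,3a,4,5,6,8a-octahydroazulen-4-yl 4-(acetyloxy)benzoate
Conditions: 20 (1.2 equiv), Et3N, DMAP (cat.), CH2Cl2, 0 °C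
Reagents that add atoms: none
Why: DMAP-catalysed acylation distinguishes the single secondary alcohol (C4) from the two tertiary alcohols, which do not react under these conditions.

Step 14
Reactants: 21
Product: 22 (3R,3aS,4S,6R,8aS)-3,6-dihydroxy-6,8a-dimethyl-3-(propan-2-yl)-1,2,3,3a,4,5,6,8a-octahydroazulen-4-yl 4-hydroxybenzoate (target)
Conditions: NH4OAc, MeOH/H2O, rt
Reagents that add atoms: none
Why: Mild transesterification removes the aryl acetate, which is far more electrophilic than the hindered secondary benzoate, so the phenol is released without touching the C4 ester.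

**Compound list**

1 | 3-methylcyclopent-2-en-1-one | CC1=CC(=O)CC1 | starting material
2 | 5-bromo-2-methylpent-2-ene | CC(C)=CCCBr | starting material
3 | (4-methylpent-3-en-1-yl)magnesium bromide | CC(C)=CCC[Mg]Br | intermediate (not isolated)
4 | (3S)-3-methyl-3-(4-methylpent-3-en-1-yl)cyclopentan-1-one | C[C@]1(CCC=C(C)C)CCC(=O)C1 | intermediate
5 | trimethyl{[(4S)-4-methyl-4-(4-methylpent-3-en-1-yl)cyclopent-1-en-1-yl]oxy}silane | C[C@]1(CCC=C(C)C)CC=C(O[Si](C)(C)C)C1 | intermediate (not isolated)
6 | (4R)-4-methyl-4-(4-methylpent-3-en-1-yl)cyclopent-2-en-1-one | C[C@]1(CCC=C(C)C)C=CC(=O)C1 | intermediate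
7 | (4R)-4-[2-(3,3-dimethyloxiran-2-yl)ethyl]-4-methylcyclopent-2-en-1-one (oxirane epimers) | C[C@]1(CCC2OC2(C)C)C=CC(=O)C1 | intermediate
8 | (4R)-4-methyl-4-(4-methyl-3-oxopentyl)cyclopent-2-en-1-one | C[C@]1(CCC(=O)C(C)C)C=CC(=O)C1 | intermediate
9 | (3aS,6R,6aR)-6-hydroxy-3a-methyl-6-(propan-2-yl)-4,5,6,6a-tetrahydropentalen-1(3aH)-one | CC(C)[C@]1(O)CC[C@@]2(C)C=CC(=O)[C@@H]12 | intermediate
10 | (1R,3aS)-3a-methyl-1-(propan-2-yl)-1,6-bis[(trimethylsilyl)oxy]-1,2,3,3a-tetrahydropentalene | CC(C)[C@]1(O[Si](C)(C)C)CC[C@@]2(C)C=CC(O[Si](C)(C)C)=C12 | intermediate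
11 | dichloroacetyl chloride | ClC(Cl)C(Cl)=O | starting material
12 | dichloroketene | ClC(Cl)=C=O | intermediate (not isolated)
13 | (1S,4R,7S,10R)-3,3-dichloro-7-methyl-10-(propan-2-yl)-4,10-bis[(trimethylsilyl)oxy]tricyclo[5.3.0.0^1,4]dec-5-en-2-one | CC(C)[C@]1(O[Si](C)(C)C)CC[C@@]2(C)C=C[C@]3(O[Si](C)(C)C)C(Cl)(Cl)C(=O)[C@]123 | intermediate
14 | (1S,4R,7S,10R)-7-methyl-10-(propan-2-yl)-4,10-bis[(trimethylsilyl)oxy]tricyclo[5.3.0.0^1,4]dec-5-en-2-one | CC(C)[C@]1(O[Si](C)(C)C)CC[C@@]2(C)C=C[C@]3(O[Si](C)(C)C)CC(=O)[C@]123 | intermediate (not isolated)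
15 | (3R,3aR,8aS)-3-hydroxy-8a-methyl-3-(propan-2-yl)-2,3,3a,8a-tetrahydroazulene-4,6(1H,5H)-dione | CC(C)[C@]1(O)CC[C@@]2(C)C=CC(=O)CC(=O)[C@@H]12 | intermediate
16 | (3R,3aS,4S,8aS)-3,4-dihydroxy-8a-methyl-3-(propan-2-yl)-2,3,3a,4,5,8a-hexahydroazulen-6(1H)-one | CC(C)[C@]1(O)CC[C@@]2(C)C=CC(=O)C[C@H](O)[C@@H]12 | intermediate
17 | (3R,3aS,4S,8aS)-8a-methyl-6-methylidene-3-(propan-2-yl)-1,2,3,3a,4,5,6,8a-octahydroazulene-3,4-diol | CC(C)[C@]1(O)CC[C@@]2(C)C=CC(=C)C[C@H](O)[C@@H]12 | intermediate
18 | (3R,3aS,4S,6R,8aS)-8a-methyl-3-(propan-2-yl)-2,3,3a,4,5,8a-hexahydro-1H-spiro[azulene-6,2'-oxirane]-3,4-diol | CC(C)[C@]1(O)CC[C@@]2(C)C=C[C@]3(OC3)C[C@H](O)[C@@H]12 | intermediate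
19 | (3R,3aS,4S,6R,8aS)-6,8a-dimethyl-3-(propan-2-yl)-1,2,3,3a,4,5,6,8a-octahydroazulene-3,4,6-triol | CC(C)[C@]1(O)CC[C@@]2(C)C=C[C@](C)(O)C[C@H](O)[C@@H]12 | intermediate
20 | 4-acetoxybenzoyl chloride | CC(=O)Oc1ccc(cc1)C(Cl)=O | starting material
21 | (3R,3aS,4S,6R,8aS)-3,6-dihydroxy-6,8a-dimethyl-3-(propan-2-yl)-1,2,3,3a,4,5,6,8a-octahydroazulen-4-yl 4-(acetyloxy)benzoate | CC(C)[C@]1(O)CC[C@@]2(C)C=C[C@](C)(O)C[C@H](OC(=O)c3ccc(OC(C)=O)cc3)[C@@H]12 | intermediate
22 | (3R,3aS,4S,6R,8aS)-3,6-dihydroxy-6,8a-dimethyl-3-(propan-2-yl)-1,2,3,3a,4,5,6,8a-octahydroazulen-4-yl 4-hydroxybenzoate | CC(C)[C@]1(O)CC[C@@]2(C)C=C[C@](C)(O)C[C@H](OC(=O)c3ccc(O)cc3)[C@@H]12 | target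

**Summary**

Total step count: 14. Longest linear sequence: 14 steps (1 → 22; 2, 11 and 20 are commercial inputs).

Steps most likely to fail:

1. Step 7. The enol ether carbon C3a is flanked by two fully substituted carbons, so the cycloaddition may be slow enough for ketene oligomerisation or C-acylation with loss of the silyl group to take over. The fallback expands ring B before ring A exists; it sets out from 6 and returns at 15. Compound 6 is converted with LiN(iPr)2/Me3SiCl into 5-methyl-5-(4-methylpent-3-en-1-yl)-2-(trimethylsilyloxy)cyclopenta-1,3-diene F1, whose reacting terminus is an unhindered CH. Dichloroketene 12 (from 11 and Et3N) should give the dichlorocyclobutanone F2, Zn/AcOH the dechlorinated cyclobutanone F3, and Bu4NF/AcOH the ring-expanded cycloheptenedione F4. mCPBA then epoxidises the side chain to the epoxy dione F5, and BF3·OEt2 rearranges it to the triketone F6. Finally an intramolecular aldol addition of the diketone dianion (excess LiN(SiMe3)2, THF; C3a is the only γ-position that bears hydrogen) onto the isopropyl ketone closes ring A. The three-atom tether enforces cis ring fusion and chelation sets C3, which gives 15.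

2. Step 5. Enolisation may be unselective: side-chain enolates can form instead of the C3a enolate, and the isopropyl-ketone enolate could add in Michael fashion to the enone, or the ketol could revert. The fallback makes the C3a enolate regiospecifically; it sets out from 6 and returns at 9. α'-Bromination of 6 (LiN(iPr)2, then N-bromosuccinimide, −78 °C) gives the bromo enone F7, mCPBA gives the bromo epoxide F8, and BF3·OEt2 gives the bromo diketone F9. SmI2 (THF, −78 °C) reduces only the C–Br bond, and the resulting samarium enolate at C3a adds to the isopropyl ketone through a chelate (intramolecular Reformatsky-type aldol) to give 9.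

3. Step 9. Once the new C4 hydroxyl exists it can itself direct hydride to the C6 carbonyl, so over-reduction may compete, while the hindered tertiary C3 hydroxyl may exchange onto boron only slowly. The fallback reduces both carbonyls on purpose and re-oxidises one; it sets out from 15 and returns at 16. Excess Me4NBH(OAc)3 (MeCN/AcOH, rt) gives the azulene-3,4,6-triol F10 (C4 set by delivery from the C3 hydroxyl), and MnO2 (CH2Cl2, rt) oxidises only the allylic C6 alcohol to give 16.

**Further compounds**

F1 | step 7 | (5S)-5-methyl-5-(4-methylpent-3-en-1-yl)-2-(trimethylsilyloxy)cyclopenta-1,3-diene | C[C@]1(CCC=C(C)C)C=CC(O[Si](C)(C)C)=C1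
F2 | step 7 | (4S)-7,7-dichloro-4-methyl-4-(4-methylpent-3-en-1-yl)-1-[(trimethylsilyl)oxy]bicyclo[3.2.0]hept-2-en-6-one (cis-fused) | C[C@]1(CCC=C(C)C)C=CC2(O[Si](C)(C)C)C(Cl)(Cl)C(=O)C12
F3 | step 7 | (4S)-4-methyl-4-(4-methylpent-3-en-1-yl)-1-[(trimethylsilyl)oxy]bicyclo[3.2.0]hept-2-en-6-one (cis-fused) | C[C@]1(CCC=C(C)C)C=CC2(O[Si](C)(C)C)CC(=O)C12
F4 | step 7 | (6R)-6-methyl-6-(4-methylpent-3-en-1-yl)cyclohept-4-ene-1,3-dione | C[C@]1(CCC=C(C)C)C=CC(=O)CC(=O)C1
F5 | step 7 | (6R)-6-[2-(3,3-dimethyloxiran-2-yl)ethyl]-6-methylcyclohept-4-ene-1,3-dione (oxirane epimers) | C[C@]1(CCC2OC2(C)C)C=CC(=O)CC(=O)C1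
F6 | step 7 | (6R)-6-methyl-6-(4-methyl-3-oxopentyl)cyclohept-4-ene-1,3-dione | C[C@]1(CCC(=O)C(C)C)C=CC(=O)CC(=O)C1
F7 | step 5 | (4S)-5-bromo-4-methyl-4-(4-methylpent-3-en-1-yl)cyclopent-2-en-1-one (C5 epimers) | C[C@]1(CCC=C(C)C)C=CC(=O)C1Br
F8 | step 5 | (4S)-5-bromo-4-[2-(3,3-dimethyloxiran-2-yl)ethyl]-4-methylcyclopent-2-en-1-one (epimers) | C[C@]1(CCC2OC2(C)C)C=CC(=O)C1Br
F9 | step 5 | (4S)-5-bromo-4-methyl-4-(4-methyl-3-oxopentyl)cyclopent-2-en-1-one (C5 epimers) | C[C@]1(CCC(=O)C(C)C)C=CC(=O)C1Br
F10 | step 9 | (3R,3aS,4S,8aS)-8a-methyl-3-(propan-2-yl)-1,2,3,3a,4,5,6,8a-octahydroazulene-3,4,6-triol (C6 epimers) | CC(C)[C@]1(O)CC[C@@]2(C)C=CC(O)C[C@H](O)[C@@H]12
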